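**Retrosynthetic overview**
1. Target 12 ⇐ 10 by olefin cross-metathesis (but-2-enyl → prenyl on the bridgehead).
2. 10 ⇐ 8 by anodic 5-exo cyclization/hydroxylation: forms the C5–C6 bond, closes the five-membered ring onto the existing six-membered ring (giving the bicyclo[3.2.1]octane) and sets C1, C5 and C6.
3. 8 ⇐ 5 + (R)-but-3-en-2-ol 6 by Mitsunobu etherification and dearomative Claisen shift; the carbinol stereocenter is transferred to the quaternary ring carbon.
4. 5 ⇐ 2-methylphloroglucinol 1 by Friedel–Crafts acylation and C-prenylation.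
5. Ring order: the six-membered ring is the starting arene; the five-membered ring is closed last, in the electrochemical step. (R)-But-3-en-2-ol is the only source of chirality.

Assumption: the enolized β-triketone is drawn as one tautomer throughout, tautomers count as one compound, and CIP descriptors refer to the tautomer drawn.

**Step 1**
Reactants: 1 2-methylbenzene-1,3,5-triol (2-methylphloroglucinol); 2 2-methylpropanoyl chloride
Product: 3 1-(2,4,6-trihydroxy-3-methylphenyl)-2-methylpropan-1-one
Conditions: AlCl3 (3 equiv), PhNO2, 65 °C; aq. HCl work-up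
Reagents that add atoms: 2-methylpropanoyl chloride (compound 2), CC(C)C(Cl)=O
Why: Friedel–Crafts acylation of the strongly activated ring, whose two free positions are equivalent, so one monoketone forms; no stereocenter.

**Step 2**
Reactants: 3 1-(2,4,6-trihydroxy-3-methylphenyl)-2-methylpropan-1-one; 4 1-bromo-3-methylbut-2-ene (prenyl bromide)
Product: 5 1-[2,4,6-trihydroxy-3-methyl-5-(3-methylbut-2-en-1-yl)phenyl]-2-methylpropan-1-one
Conditions: prenyl bromide (1.1 equiv), 10% aq. KOH, 0 °C
Reagents that add atoms: 1-bromo-3-methylbut-2-ene (compound 4), CC(C)=CCBr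
Why: C-alkylation of the ambident phloroglucinol phenolate in water at the only unsubstituted ring carbon (aromatic C-prenylation); no stereocenter.

**Step 3**
Reactants: 5 1-[2,4,6-trihydroxy-3-methyl-5-(3-methylbut-2-en-1-yl)phenyl]-2-methylpropan-1-one; 6 (R)-but-3-en-2-ol
Product: 8 (6R)-6-[(2E)-but-2-en-1-yl]-3,5-dihydroxy-4-methyl-6-(3-methylbut-2-en-1-yl)-2-(2-methylpropanoyl)cyclohexa-2,4-dien-1-one, via aryl ether 7 (not isolated)
Conditions: PPh3, DIAD, toluene, 0 °C to rt; then 110 °C, 6 h
Reagents that add atoms: (R)-but-3-en-2-ol (compound 6), C[C@@H](O)C=C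
Why: Mitsunobu etherification of the most acidic, non-chelated para-OH with inversion gives the (S)-ether 7, and its dearomative aromatic Claisen [3,3] rearrangement through a chair transition state with the methyl group equatorial delivers the allyl terminus to one face of the prenyl-bearing ortho carbon, setting the quaternary center (6R) and the E-alkene by 1,3-chirality transfer (the isomer from migration to the methyl-bearing ortho carbon is removed by chromatography).

**Step 4**
Reactants: 8 (6R)-6-[(2E)-but-2-en-1-yl]-3,5-dihydroxy-4-methyl-6-(3-methylbut-2-en-1-yl)-2-(2-methylpropanoyl)cyclohexa-2,4-dien-1-one; 9 water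
Product: 10 (1R,5R,6R)-1-[(2E)-but-2-en-1-yl]-4-hydroxy-6-(2-hydroxypropan-2-yl)-5-methyl-3-(2-methylpropanoyl)bicyclo[3.2.1]oct-3-ene-2,8-dione
Conditions: graphite anode, Pt cathode, undivided cell, 5 mA cm−2, 2.2 F mol−1, LiClO4 (0.1 M), 2,6-lutidine (0.2 equiv), MeCN/H2O 9:1, rt
Reagents that add atoms: water (compound 9), O
Why: Proposed new method: anodic oxidation of the enolized β-triketone gives the carbon radical at the methyl-bearing carbon, which closes 5-exo-trig onto the electron-rich trisubstituted prenyl alkene in preference to the disubstituted butenyl group, and the tertiary radical is oxidized at the anode to a cation that water captures (radical–polar crossover), so the quaternary center of 8 dictates which face is bridged (C1 and C5) and the hydroxyisopropyl group takes the exo position away from the diketone bridge (C6); the closest known reaction type is the Mn(OAc)3-mediated oxidative radical cyclization of dearomatized acylphloroglucinols.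

**Step 5**
Reactants: 10 (1R,5R,6R)-1-[(2E)-but-2-en-1-yl]-4-hydroxy-6-(2-hydroxypropan-2-yl)-5-methyl-3-(2-methylpropanoyl)bicyclo[3.2.1]oct-3-ene-2,8-dione; 11 2-methylbut-2-ene
Product: 12 (1R,5R,6R)-4-hydroxy-6-(2-hydroxypropan-2-yl)-5-methyl-1-(3-methylbut-2-en-1-yl)-3-(2-methylpropanoyl)bicyclo[3.2.1]oct-3-ene-2,8-dione
Conditions: second-generation Grubbs catalyst RuCl2(PCy3)(H2IMes)(=CHPh) (5 mol %), 2-methylbut-2-ene (excess), CH2Cl2, 40 °C
Reagents that add atoms: 2-methylbut-2-ene (compound 11), CC=C(C)C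
Why: Olefin cross-metathesis with excess 2-methylbut-2-ene exchanges the ethylidene terminus for isopropylidene, the trisubstituted product is inert to further metathesis, and no stereocenter is touched.

**Compound list**
1 | 2-methylbenzene-1,3,5-triol | Cc1c(O)cc(O)cc1O | starting material
2 | 2-methylpropanoyl chloride | CC(C)C(Cl)=O | starting material
3 | 1-(2,4,6-trihydroxy-3-methylphenyl)-2-methylpropan-1-one | CC(C)C(=O)c1c(O)cc(O)c(C)c1O | intermediate
4 | 1-bromo-3-methylbut-2-ene | CC(C)=CCBr | starting material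
5 | 1-[2,4,6-trihydroxy-3-methyl-5-(3-methylbut-2-en-1-yl)phenyl]-2-methylpropan-1-one | CC(C)C(=O)c1c(O)c(C)c(O)c(CC=C(C)C)c1O | intermediate
6 | (R)-but-3-en-2-ol | C[C@@H](O)C=C | starting material
7 | 1-[4-{[(2S)-but-3-en-2-yl]oxy}-2,6-dihydroxy-3-methyl-5-(3-methylbut-2-en-1-yl)phenyl]-2-methylpropan-1-one | C[C@H](Oc1c(C)c(O)c(C(=O)C(C)C)c(O)c1CC=C(C)C)C=C | intermediate
8 | (6R)-6-[(2E)-but-2-en-1-yl]-3,5-dihydroxy-4-methyl-6-(3-methylbut-2-en-1-yl)-2-(2-methylpropanoyl)cyclohexa-2,4-dien-1-one | CC(C)C(=O)C1=C(O)C(C)=C(O)[C@](CC=C(C)C)(C/C=C/C)C1=O | intermediate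
9 | water | O | starting material
10 | (1R,5R,6R)-1-[(2E)-but-2-en-1-yl]-4-hydroxy-6-(2-hydroxypropan-2-yl)-5-methyl-3-(2-methylpropanoyl)bicyclo[3.2.1]oct-3-ene-2,8-dione | C/C=C/C[C@@]12C[C@@H](C(C)(C)O)[C@@](C)(C1=O)C(O)=C(C(=O)C(C)C)C2=O | intermediate
11 | 2-methylbut-2-ene | CC=C(C)C | starting material
12 | (1R,5R,6R)-4-hydroxy-6-(2-hydroxypropan-2-yl)-5-methyl-1-(3-methylbut-2-en-1-yl)-3-(2-methylpropanoyl)bicyclo[3.2.1]oct-3-ene-2,8-dione | CC(C)=CC[C@@]12C[C@@H](C(C)(C)O)[C@@](C)(C1=O)C(O)=C(C(=O)C(C)C)C2=O | target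

**Step count and risks**
Total step count: 5. Longest linear sequence: 5 steps (1 → 3 → 5 → 8 → 10 → 12).

Steps most likely to fail: 3, 4 and 5.

Step 3. The ether oxygen of 7 is flanked by the methyl-bearing and the prenyl-bearing ring carbons, and nothing strongly favors one over the other. The [3,3] shift may therefore give much of the unwanted regioisomer; the Mitsunobu reaction on this doubly flanked phenol may also be slow. The fallback sets out from 3 and comes back at 8. It places the ether on the oxygen whose only open ortho carbon is the one that must become quaternary.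
- The para-OH of 3 is silylated (TBSCl, imidazole, DMF) to 1-(4-{[tert-butyl(dimethyl)silyl]oxy}-2,6-dihydroxy-3-methylphenyl)-2-methylpropan-1-one F1.
- Mitsunobu reaction of F1 with (S)-but-3-en-2-ol (PPh3, DIAD) at the less hindered ortho-OH, next to the free ring CH, gives 1-(6-{[(2R)-but-3-en-2-yl]oxy}-4-{[tert-butyl(dimethyl)silyl]oxy}-2-hydroxy-3-methylphenyl)-2-methylpropan-1-one F2.
- TBAF in THF gives 1-(6-{[(2R)-but-3-en-2-yl]oxy}-2,4-dihydroxy-3-methylphenyl)-2-methylpropan-1-one F3.
- C-prenylation with prenyl bromide 4 in aq. KOH gives 1-[2-{[(2R)-but-3-en-2-yl]oxy}-4,6-dihydroxy-5-methyl-3-(3-methylbut-2-en-1-yl)phenyl]-2-methylpropan-1-one F4.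
- Heating F4 in toluene at 110 °C moves the allyl group only to the prenyl-bearing carbon, because the other ortho carbon carries the acyl group, and returns 8 with the same (6R) configuration.

Step 4. This is the proposed new step. The radical may also attack the butenyl group, the tertiary cation may lose a proton to give the isopropenyl compound, and product 10 may be over-oxidized. The fallback uses known chemistry, sets out from 8 and comes back at 10.
- PhI(OAc)2 and TEMPO in THF (−78 °C to rt) effect the same 5-exo radical cyclization with radical capture, giving (1R,5R,6R)-1-[(2E)-but-2-en-1-yl]-4-hydroxy-5-methyl-3-(2-methylpropanoyl)-6-{2-[(2,2,6,6-tetramethylpiperidin-1-yl)oxy]propan-2-yl}bicyclo[3.2.1]oct-3-ene-2,8-dione F5.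
- Zn in AcOH cleaves the N–O bond of F5 and gives 10.

Step 5. The enolized triketone may bind the ruthenium catalyst, and metathesis next to the quaternary bridgehead may stall. The fallback sets out from 10 and comes back at 12.
- OsO4 (cat.), NaIO4 and 2,6-lutidine in dioxane/H2O cleave the butenyl alkene, the only non-enolic alkene, to 2-[(1S,5R,6R)-4-hydroxy-6-(2-hydroxypropan-2-yl)-5-methyl-3-(2-methylpropanoyl)-2,8-dioxobicyclo[3.2.1]oct-3-en-1-yl]acetaldehyde F6 (the descriptor at C1 changes only because the CIP priorities change).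
- Wittig olefination of F6 with excess isopropylidenetriphenylphosphorane (from isopropyltriphenylphosphonium iodide and n-butyllithium, THF) gives 12.

**Further compounds**
F1 | step 3 | 1-(4-{[tert-butyl(dimethyl)silyl]oxy}-2,6-dihydroxy-3-methylphenyl)-2-methylpropan-1-one | CC(C)C(=O)c1c(O)cc(O[Si](C)(C)C(C)(C)C)c(C)c1O
F2 | step 3 | 1-(6-{[(2R)-but-3-en-2-yl]oxy}-4-{[tert-butyl(dimethyl)silyl]oxy}-2-hydroxy-3-methylphenyl)-2-methylpropan-1-one | CC(C)C(=O)c1c(O[C@H](C)C=C)cc(O[Si](C)(C)C(C)(C)C)c(C)c1O
F3 | step 3 | 1-(6-{[(2R)-but-3-en-2-yl]oxy}-2,4-dihydroxy-3-methylphenyl)-2-methylpropan-1-one | CC(C)C(=O)c1c(O[C@H](C)C=C)cc(O)c(C)c1O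
F4 | step 3 | 1-[2-{[(2R)-but-3-en-2-yl]oxy}-4,6-dihydroxy-5-methyl-3-(3-methylbut-2-en-1-yl)phenyl]-2-methylpropan-1-one | CC(C)C(=O)c1c(O[C@H](C)C=C)c(CC=C(C)C)c(O)c(C)c1O
F5 | step 4 | (1R,5R,6R)-1-[(2E)-but-2-en-1-yl]-4-hydroxy-5-methyl-3-(2-methylpropanoyl)-6-{2-[(2,2,6,6-tetramethylpiperidin-1-yl)oxy]propan-2-yl}bicyclo[3.2.1]oct-3-ene-2,8-dione | C/C=C/C[C@@]12C[C@@H](C(C)(C)ON3C(C)(C)CCCC3(C)C)[C@@](C)(C1=O)C(O)=C(C(=O)C(C)C)C2=O
F6 | step 5 | 2-[(1S,5R,6R)-4-hydroxy-6-(2-hydroxypropan-2-yl)-5-methyl-3-(2-methylpropanoyl)-2,8-dioxobicyclo[3.2.1]oct-3-en-1-yl]acetaldehyde | O=CC[C@@]12C[C@@H](C(C)(C)O)[C@@](C)(C1=O)C(O)=C(C(=O)C(C)C)C2=O
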